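**Retrosynthetic overview**

1. Numbering used throughout: C1 (the =CH2-bearing ring carbon), C2, C3, C4 (ring-fusion CH), C5 (quaternary C with CH3 and side chain), C6 (CHBr), C7, C8, C9 (ring-fusion C–CH3), C10 (CH–CH2Ar); ring A = C1–C2–C3–C4–C9–C10, ring B = C4–C5–C6–C7–C8–C9.
2. Enabling feature: in ring B the C5–C6 edge (a quaternary carbon next to a carbon–heteroatom carbon) can be read as the enol ether of a C6 ketone, and C9 carries a methyl group that can be held as a formyl group. Ring B is then the [4+2] adduct of a 2-silyloxy diene C4=C5–C6(OSi)=C7 and a 2-substituted acrolein C8=C9(CHO); because C4–C9 is the ring fusion, a C3–C2–C1–C10 tether between the partners closes ring A in the same event.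
3. Key disconnection: the whole decalin ⇐ one acyclic enone–enal with a single stereocentre (C10, carrying the aryl-methyl arm) by tandem silyl dienol ether formation/intramolecular Diels–Alder reaction. Rings A and B form together; no carbocycle exists before this step.
4. After the key step: C9 CHO ⇒ CH3; C5 quaternary centre by Mukaiyama–Michael addition of the cycloadduct's enol ether; C6 ketone ⇒ alkenyl bromide ⇒ equatorial C6–Br (HAT hydrogenation); side-chain alkene ⇒ (S)-epoxide ⇒ bromohydrin ⇒ bromochloride through a bromonium ion; C1 ketal ⇒ ketone ⇒ methylidene; phenol unmasked last.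
5. Before the key step: C10 by Evans alkylation with the benzylic bromide from 2,4-dibromo-6-methylphenol; chain by Weinreb ketone synthesis, Wittig enone formation and α-methylenation of an aldehyde.

Key step: step 12

Remark: α = the face of C4–H, β = the face of the C9 angular group; Ar = 3,5-dibromo-2-(triisopropylsilyloxy)phenyl; it is assumed that the ent-Shi ketone of step 19 (made from L-sorbose) is available as a reagent and that any minor bromohydrin regioisomer from step 21 converges on the same bromonium ion in step 22.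

**Route**

Step 1
Reactants: 1 2,4-dibromo-6-methylphenol
Product: 2 (2,4-dibromo-6-methylphenoxy)tri(propan-2-yl)silane
Conditions: NaH, i-Pr3SiCl, THF, 0 to 23 °C
Reagents that add atoms: chlorotri(propan-2-yl)silane, CC(C)[Si](Cl)(C(C)C)C(C)C
Why: O-silylation of the sodium phenoxide should mask the acidic OH with a hindered silyl ether that survives bases, ylides, Lewis acids and brief aqueous acid and is removed by fluoride at the end.

Step 2
Reactants: 2 (2,4-dibromo-6-methylphenoxy)tri(propan-2-yl)silane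
Product: 3 [2,4-dibromo-6-(bromomethyl)phenoxy]tri(propan-2-yl)silane (ArCH2Br)
Conditions: NBS, AIBN (cat.), PhCF3, 80 °C
Reagents that add atoms: N-bromosuccinimide, O=C1CCC(=O)N1Br
Why: Wohl–Ziegler radical bromination should take place at the only benzylic C–H bonds, the electron-poor ring being inert to ring bromination.

Step 3
Reactants: 4 (4S)-4-benzyl-1,3-oxazolidin-2-one; 5 pent-4-enoyl chloride
Product: 6 (4S)-4-benzyl-3-(pent-4-enoyl)-1,3-oxazolidin-2-one
Conditions: n-BuLi, THF, −78 °C; then 5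
Reagents that add atoms: none
Why: N-acylation of the lithiated oxazolidinone attaches the Evans auxiliary to the chain that becomes C1, C10, C9 and the carbon of the later angular methyl group.

Step 4
Reactants: 6 (4S)-4-benzyl-3-(pent-4-enoyl)-1,3-oxazolidin-2-one; 3 [2,4-dibromo-6-(bromomethyl)phenoxy]tri(propan-2-yl)silane
Product: 7 (4S)-4-benzyl-3-[(2R)-2-(ArCH2)pent-4-enoyl]-1,3-oxazolidin-2-one
Conditions: NaN(SiMe3)2, THF, −78 °C; then 3, −78 to −40 °C
Reagents that add atoms: none
Why: Evans asymmetric alkylation: the chelated Z-enolate should be attacked by the benzylic bromide on the face away from the auxiliary benzyl group, which sets C10 in the configuration of the target.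

Step 5
Reactants: 7 (4S)-4-benzyl-3-[(2R)-2-(ArCH2)pent-4-enoyl]-1,3-oxazolidin-2-one
Product: 8 (2R)-2-(ArCH2)-N-methoxy-N-methylpent-4-enamide
Conditions: MeNH(OMe)·HCl, AlMe3, CH2Cl2, 0 to 23 °C
Reagents that add atoms: N,O-dimethylhydroxylamine hydrochloride, CNOC.Cl
Why: Aluminium-amide transamidation (Weinreb amide formation) should cleave the auxiliary without touching the α-stereocentre.

Step 6
Reactants: 8 (2R)-2-(ArCH2)-N-methoxy-N-methylpent-4-enamide
Product: 9 (4R)-4-(ArCH2)-1-(1,3-dioxolan-2-yl)hept-6-en-3-one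
Conditions: BrCH2CH2CH(OCH2CH2O), Mg, THF, 25 °C; then 8, 0 °C
Reagents that add atoms: 2-(2-bromoethyl)-1,3-dioxolane (as its Grignard reagent), BrCCC1OCCO1
Why: Weinreb ketone synthesis: the chelated tetrahedral intermediate should stop at mono-addition and bring in C2–C4 with C4 masked as an acetal, alkyl Grignard reagents not exchanging with aryl bromides at 0 °C.

Step 7
Reactants: 9 (4R)-4-(ArCH2)-1-(1,3-dioxolan-2-yl)hept-6-en-3-one
Product: 10 2-[(2R)-1-Ar-pent-4-en-2-yl]-2-[2-(1,3-dioxolan-2-yl)ethyl]-1,3-dioxolane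
Conditions: (Me3SiOCH2)2, TMSOTf (cat.), CH2Cl2, −78 to −20 °C
Reagents that add atoms: 1,2-bis(trimethylsilyloxy)ethane, C[Si](C)(C)OCCO[Si](C)(C)C
Why: Silyl-triflate-catalysed ketalisation with the bis-silyl ether of glycol at low temperature should protect the C1 ketone without enolising the adjacent C10 stereocentre.

Step 8
Reactants: 10 2-[(2R)-1-Ar-pent-4-en-2-yl]-2-[2-(1,3-dioxolan-2-yl)ethyl]-1,3-dioxolane
Product: 11 3-{2-[(2R)-1-Ar-pent-4-en-2-yl]-1,3-dioxolan-2-yl}propanal
Conditions: TESOTf, 2,4,6-collidine, CH2Cl2, 0 °C; then H2O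
Reagents that add atoms: water, O
Why: Chemoselective acetal cleavage: silyl triflate and collidine should convert only the aldehyde-derived dioxolane into a collidinium salt that water hydrolyses, the hindered ketone ketal being left intact.

Step 9
Reactants: 11 3-{2-[(2R)-1-Ar-pent-4-en-2-yl]-1,3-dioxolan-2-yl}propanal
Product: 12 (3E)-3-methyl-6-{2-[(2R)-1-Ar-pent-4-en-2-yl]-1,3-dioxolan-2-yl}hex-3-en-2-one
Conditions: Ph3P=C(Me)COMe, PhMe, 90 °C
Reagents that add atoms: 3-(triphenyl-λ5-phosphanylidene)butan-2-one, CC(=O)C(C)=P(c1ccccc1)(c1ccccc1)c1ccccc1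
Why: Wittig olefination with the stabilised α-methyl ylide should give the (E)-trisubstituted enone C4=C5(CH3)–C6(=O)–C7H3.

Step 10
Reactants: 12 (3E)-3-methyl-6-{2-[(2R)-1-Ar-pent-4-en-2-yl]-1,3-dioxolan-2-yl}hex-3-en-2-one
Product: 13 (3S)-4-Ar-3-{2-[(3E)-4-methyl-5-oxohex-3-en-1-yl]-1,3-dioxolan-2-yl}butanal
Conditions: OsO4 (cat.), NaIO4, 2,6-lutidine, dioxane/H2O, 23 °C
Reagents that add atoms: sodium periodate (oxygen, relayed by OsO4), [Na+].[O-]I(=O)(=O)=O
Why: Johnson–Lemieux oxidative cleavage: OsO4 should dihydroxylate the electron-rich terminal alkene far faster than the electron-poor trisubstituted enone, and periodate cleaves the diol to the aldehyde.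

Step 11
Reactants: 13 (3S)-4-Ar-3-{2-[(3E)-4-methyl-5-oxohex-3-en-1-yl]-1,3-dioxolan-2-yl}butanal
Product: 14 (3S)-4-Ar-2-methylidene-3-{2-[(3E)-4-methyl-5-oxohex-3-en-1-yl]-1,3-dioxolan-2-yl}butanal
Conditions: 37% aq. CH2O, pyrrolidine (cat.), EtCO2H (cat.), i-PrOH, 45 °C
Reagents that add atoms: formaldehyde, C=O
Why: Amine-catalysed α-methylenation (Mannich condensation/elimination) of the aldehyde should create the C8=C9 double bond of a 2-substituted acrolein, ketones not reacting under these conditions.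

Step 12
Reactants: 14 (3S)-4-Ar-2-methylidene-3-{2-[(3E)-4-methyl-5-oxohex-3-en-1-yl]-1,3-dioxolan-2-yl}butanal
Product: 16 cycloadduct (trans-fused Δ5-octalin; C1 ethylene ketal; 5-methyl-6-TBSO enol ether; 9β-CHO; 10β-CH2Ar; 4α-H), via silyl dienol ether 15 (not isolated)
Conditions: TBSOTf, Et3N, CH2Cl2, −78 to 23 °C
Reagents that add atoms: tert-butyldimethylsilyl trifluoromethanesulfonate, CC(C)(C)[Si](C)(C)OS(=O)(=O)C(F)(F)F
Why: Et3N/TBSOTf should silylate the methyl ketone at C7 to the cross-conjugated 2-silyloxy diene 15 (C4=C5–C6(OTBS)=C7), which then undergoes an intramolecular normal-demand Diels–Alder reaction with the 2-substituted acrolein C8=C9(CHO), the nucleophilic terminus C7 bonding to the β-carbon C8 and C4 to C9 (concerted but asynchronous; a stepwise Mukaiyama–Michael/Michael course would form the same two bonds). The closest known reaction types are the silyl triflate/amine-triggered intramolecular Diels–Alder (double Michael) reaction of tethered enone–acceptor pairs and the Lewis-acid-promoted cycloaddition of 2-silyloxy dienes with 2-alkyl acroleins. Ring B (C4–C5–C6–C7–C8–C9) closes as the [4+2] cyclohexene ring, and ring A (C1–C2–C3–C4–C9–C10) closes through the same C4–C9 bond by way of the four-atom tether in a chair-like arrangement. C4 and C9 are set relative to each other by suprafacial addition to the (E)-diene with the formyl group endo, which places the tether exo and gives the trans ring fusion (C4–H α, C9–CHO β); both are set relative to C10 by the tether chair, in which the aryl-methyl group lies equatorial and so ends cis to the angular formyl group. The step needs endo (trans-fusion) and π-facial selectivity: the first should be secured by the silyl-triflate-activated formyl group and the matched polarity of the partners, the second by the single stereocentre C10 next to the dienophile.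

Step 13
Reactants: 16 cycloadduct (9β-formyl silyl enol ether ketal)
Product: 17 tosylhydrazone of 16 at the C9 formyl carbon
Conditions: TsNHNH2, MgSO4, THF, 40 °C
Reagents that add atoms: 4-methylbenzenesulfonohydrazide, Cc1ccc(cc1)S(=O)(=O)NN
Why: Hydrazone condensation at the only carbonyl group prepares the activating formyl group for deoxygenation under neutral conditions that the silyl enol ether and the ketal should tolerate.

Step 14
Reactants: 17 tosylhydrazone of 16
Product: 18 5,9β-dimethyl-6-(tert-butyldimethylsilyloxy)-10β-(ArCH2)-trans-Δ5-octalin 1-(ethylene ketal)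
Conditions: catecholborane, CHCl3, 0 to 23 °C; then NaOAc·3H2O, 60 °C
Reagents that add atoms: none
Why: Tosylhydrazone reduction with catecholborane (hydroboration of C=N, then acetate-induced loss of sulfinate and N2 from the diazene) should turn the activating formyl group into the C9 methyl group without basic or strongly reducing conditions.

Step 15
Reactants: 18 5,9β-dimethyl-6-(tert-butyldimethylsilyloxy)-10β-(ArCH2)-trans-Δ5-octalin 1-(ethylene ketal)
Product: 19 5β,9β-dimethyl-5α-(3-oxopropyl)-10β-(ArCH2)-trans-decalin-6-one 1-(ethylene ketal)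
Conditions: acrolein, BF3·OEt2, i-PrOH, CH2Cl2, −78 °C
Reagents that add atoms: acrolein, C=CC=O
Why: Mukaiyama–Michael addition: C5 of the regiodefined enol ether should attack BF3-activated acrolein from the α face, anti to the axial C9 methyl group, which sets the quaternary centre C5 with the methyl axial (β) and the new chain equatorial (α).

Step 16
Reactants: 19 5β,9β-dimethyl-5α-(3-oxopropyl)-10β-(ArCH2)-trans-decalin-6-one 1-(ethylene ketal)
Product: 20 5β,9β-dimethyl-5α-(4-methylpent-3-en-1-yl)-10β-(ArCH2)-trans-decalin-6-one 1-(ethylene ketal)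
Conditions: i-PrPPh3I, n-BuLi, THF, 0 °C; then 19, −78 to 0 °C
Reagents that add atoms: isopropyltriphenylphosphonium iodide, CC(C)[P+](c1ccccc1)(c1ccccc1)c1ccccc1.[I-]
Why: Wittig olefination with the non-stabilised isopropylidene ylide should convert only the aldehyde, the neopentyl C6 ketone being too hindered to react.

Step 17
Reactants: 20 5β,9β-dimethyl-5α-(4-methylpent-3-en-1-yl)-10β-(ArCH2)-trans-decalin-6-one 1-(ethylene ketal)
Product: 21 C6 hydrazone of 20
Conditions: N2H4·H2O, AcOH (cat.), EtOH, 80 °C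
Reagents that add atoms: hydrazine hydrate, NN.O
Why: Hydrazone condensation at C6, the only carbonyl group left, prepares the Barton alkenyl halide synthesis, which was developed for hindered ketones of this kind.

Step 18
Reactants: 21 C6 hydrazone of 20
Product: 22 6-bromo-5β,9β-dimethyl-5α-(4-methylpent-3-en-1-yl)-10β-(ArCH2)-trans-Δ6-octalin 1-(ethylene ketal)
Conditions: NBS, pyridine, CH2Cl2, −10 °C
Reagents that add atoms: N-bromosuccinimide, O=C1CCC(=O)N1Br
Why: Barton alkenyl bromide synthesis: oxidation of the hydrazone to the diazo compound, bromination and loss of N2 and of a proton from C7 (the only α-carbon with hydrogen) should give the C6=C7 bromoalkene.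

Step 19
Reactants: 22 6-bromo-5β,9β-dimethyl-5α-(4-methylpent-3-en-1-yl)-10β-(ArCH2)-trans-Δ6-octalin 1-(ethylene ketal)
Product: 23 6-bromo-5α-{2-[(2S)-3,3-dimethyloxiran-2-yl]ethyl}-5β,9β-dimethyl-10β-(ArCH2)-trans-Δ6-octalin 1-(ethylene ketal)
Conditions: ent-Shi ketone (cat.), 2KHSO5·KHSO4·K2SO4, K2CO3, Bu4NHSO4, MeCN/CH2(OMe)2/aq. buffer, 0 °C
Reagents that add atoms: potassium peroxymonosulfate (oxygen, relayed by the dioxirane of the ketone catalyst), [K+].[O-]OS(=O)(=O)O
Why: Shi epoxidation: the chiral dioxirane should oxidise the electron-rich trisubstituted side-chain alkene through a spiro transition state and set the (S) configuration at the side-chain CH under reagent control, the electron-poor bromoalkene being inert.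

Step 20
Reactants: 23 6-bromo-5α-{2-[(2S)-3,3-dimethyloxiran-2-yl]ethyl}-5β,9β-dimethyl-10β-(ArCH2)-trans-Δ6-octalin 1-(ethylene ketal)
Product: 24 6β-bromo-5α-{2-[(2S)-3,3-dimethyloxiran-2-yl]ethyl}-5β,9β-dimethyl-10β-(ArCH2)-trans-decalin 1-(ethylene ketal)
Conditions: Mn(dpm)3 (cat., dpm = dipivaloylmethanate), PhSiH3, t-BuOOH, i-PrOH, 23 °C
Reagents that add atoms: none
Why: Metal-hydride HAT hydrogenation of a haloalkene: H• should add to C7, and the α-bromo radical at C6 should take the second hydrogen on its α face (axial), away from the axial C5 methyl group, so that bromine ends equatorial (β) under thermodynamic stereocontrol, the side-chain alkene having been epoxidised beforehand so that it is neither reduced nor attacked by the radical.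

Step 21
Reactants: 24 6β-bromo-5α-{2-[(2S)-3,3-dimethyloxiran-2-yl]ethyl}-5β,9β-dimethyl-10β-(ArCH2)-trans-decalin 1-(ethylene ketal)
Product: 25 6β-bromo-5α-[(3S)-4-bromo-3-hydroxy-4-methylpentyl]-5β,9β-dimethyl-10β-(ArCH2)-trans-decalin-1-one
Conditions: 48% aq. HBr, THF, −20 to 23 °C
Reagents that add atoms: hydrogen bromide, Br; water, O
Why: Acid-mediated Markovnikov opening of the trisubstituted epoxide by bromide at the tertiary carbon should leave the C–O stereocentre untouched, and the same aqueous acid should hydrolyse the dioxolane to the C1 ketone, next to which the equatorial C10 arm is the stable epimer.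

Step 22
Reactants: 25 6β-bromo-5α-[(3S)-4-bromo-3-hydroxy-4-methylpentyl]-5β,9β-dimethyl-10β-(ArCH2)-trans-decalin-1-one
Product: 26 6β-bromo-5α-[(3R)-3-bromo-4-chloro-4-methylpentyl]-5β,9β-dimethyl-10β-(ArCH2)-trans-decalin-1-one
Conditions: PPh3, NCS, CH2Cl2, −20 to 23 °C
Reagents that add atoms: N-chlorosuccinimide, O=C1CCC(=O)N1Cl
Why: Appel-type deoxychlorination with anchimeric assistance: the oxyphosphonium group should be displaced from the back by the neighbouring bromine (inversion at the CH), and chloride should open the resulting bromonium ion at the tertiary carbon, which gives the (R)-CHBr–C(CH3)2Cl unit in the absence of any alkene that could accept the bromonium ion.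

Step 23
Reactants: 26 6β-bromo-5α-[(3R)-3-bromo-4-chloro-4-methylpentyl]-5β,9β-dimethyl-10β-(ArCH2)-trans-decalin-1-one
Product: 27 triisopropylsilyl ether of the target
Conditions: Cp2TiMe2, PhMe/THF, 70 °C, dark
Reagents that add atoms: dimethyltitanocene, [CH3-].[CH3-].[Ti+4].c1cc[cH-]c1.c1cc[cH-]c1
Why: Petasis methylenation through a non-basic titanium methylidene should convert the hindered C1 ketone into the exocyclic alkene without elimination of the alkyl halides or epimerisation at C10.

Step 24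
Reactants: 27 triisopropylsilyl ether of the target
Product: 28 target, 2,4-dibromo-6-{[(1R,4aS,5R,6R,8aS)-6-bromo-5-[(3R)-3-bromo-4-chloro-4-methylpentyl]-5,8a-dimethyl-2-methylidenedecahydronaphthalen-1-yl]methyl}phenol
Conditions: Bu4NF, AcOH, THF, 0 °C
Reagents that add atoms: none
Why: Fluoride cleavage of the aryl silyl ether under buffered conditions should free the phenol without touching the tertiary chloride, the secondary bromides or the alkene.

**Compound list**

1 | 2,4-dibromo-6-methylphenol | Cc1cc(Br)cc(Br)c1O | starting material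
2 | (2,4-dibromo-6-methylphenoxy)tri(propan-2-yl)silane | Cc1cc(Br)cc(Br)c1O[Si](C(C)C)(C(C)C)C(C)C | intermediate
3 | [2,4-dibromo-6-(bromomethyl)phenoxy]tri(propan-2-yl)silane (ArCH2Br) | BrCc1cc(Br)cc(Br)c1O[Si](C(C)C)(C(C)C)C(C)C | intermediate
4 | (4S)-4-benzyl-1,3-oxazolidin-2-one | O=C1N[C@@H](Cc2ccccc2)CO1 | starting material
5 | pent-4-enoyl chloride | C=CCCC(=O)Cl | starting material
6 | (4S)-4-benzyl-3-(pent-4-enoyl)-1,3-oxazolidin-2-one | C=CCCC(=O)N1C(=O)OC[C@@H]1Cc1ccccc1 | intermediate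
7 | (4S)-4-benzyl-3-[(2R)-2-(ArCH2)pent-4-enoyl]-1,3-oxazolidin-2-one | C=CC[C@H](Cc1cc(Br)cc(Br)c1O[Si](C(C)C)(C(C)C)C(C)C)C(=O)N1C(=O)OC[C@@H]1Cc1ccccc1 | intermediate
8 | (2R)-2-(ArCH2)-N-methoxy-N-methylpent-4-enamide | C=CC[C@H](Cc1cc(Br)cc(Br)c1O[Si](C(C)C)(C(C)C)C(C)C)C(=O)N(C)OC | intermediate
9 | (4R)-4-(ArCH2)-1-(1,3-dioxolan-2-yl)hept-6-en-3-one | C=CC[C@H](Cc1cc(Br)cc(Br)c1O[Si](C(C)C)(C(C)C)C(C)C)C(=O)CCC1OCCO1 | intermediate
10 | 2-[(2R)-1-Ar-pent-4-en-2-yl]-2-[2-(1,3-dioxolan-2-yl)ethyl]-1,3-dioxolane | C=CC[C@H](Cc1cc(Br)cc(Br)c1O[Si](C(C)C)(C(C)C)C(C)C)C1(CCC2OCCO2)OCCO1 | intermediate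
11 | 3-{2-[(2R)-1-Ar-pent-4-en-2-yl]-1,3-dioxolan-2-yl}propanal | C=CC[C@H](Cc1cc(Br)cc(Br)c1O[Si](C(C)C)(C(C)C)C(C)C)C1(CCC=O)OCCO1 | intermediate
12 | (3E)-3-methyl-6-{2-[(2R)-1-Ar-pent-4-en-2-yl]-1,3-dioxolan-2-yl}hex-3-en-2-one | C=CC[C@H](Cc1cc(Br)cc(Br)c1O[Si](C(C)C)(C(C)C)C(C)C)C1(CC/C=C(\C)C(C)=O)OCCO1 | intermediate
13 | (3S)-4-Ar-3-{2-[(3E)-4-methyl-5-oxohex-3-en-1-yl]-1,3-dioxolan-2-yl}butanal | O=CC[C@H](Cc1cc(Br)cc(Br)c1O[Si](C(C)C)(C(C)C)C(C)C)C1(CC/C=C(\C)C(C)=O)OCCO1 | intermediate
14 | (3S)-4-Ar-2-methylidene-3-{2-[(3E)-4-methyl-5-oxohex-3-en-1-yl]-1,3-dioxolan-2-yl}butanal | O=CC(=C)[C@H](Cc1cc(Br)cc(Br)c1O[Si](C(C)C)(C(C)C)C(C)C)C1(CC/C=C(\C)C(C)=O)OCCO1 | intermediate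
15 | (3S)-4-Ar-3-{2-[(3E)-5-(tert-butyldimethylsilyloxy)-4-methylhexa-3,5-dien-1-yl]-1,3-dioxolan-2-yl}-2-methylidenebutanal (silyl dienol ether) | O=CC(=C)[C@H](Cc1cc(Br)cc(Br)c1O[Si](C(C)C)(C(C)C)C(C)C)C1(CC/C=C(\C)C(=C)O[Si](C)(C)C(C)(C)C)OCCO1 | intermediate (not isolated)
16 | cycloadduct: 9β-formyl-5-methyl-6-(tert-butyldimethylsilyloxy)-10β-(ArCH2)-trans-Δ5-octalin 1-(ethylene ketal), 4α-H | O1CCOC12CC[C@@H]3C(C)=C(O[Si](C)(C)C(C)(C)C)CC[C@@]3(C=O)[C@@H]2Cc2cc(Br)cc(Br)c2O[Si](C(C)C)(C(C)C)C(C)C | intermediate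
17 | (E)-tosylhydrazone of 16 at the C9 formyl carbon | O1CCOC12CC[C@@H]3C(C)=C(O[Si](C)(C)C(C)(C)C)CC[C@@]3(/C=N/NS(=O)(=O)c3ccc(C)cc3)[C@@H]2Cc2cc(Br)cc(Br)c2O[Si](C(C)C)(C(C)C)C(C)C | intermediate
18 | 5,9β-dimethyl-6-(tert-butyldimethylsilyloxy)-10β-(ArCH2)-trans-Δ5-octalin 1-(ethylene ketal), 4α-H | O1CCOC12CC[C@@H]3C(C)=C(O[Si](C)(C)C(C)(C)C)CC[C@@]3(C)[C@@H]2Cc2cc(Br)cc(Br)c2O[Si](C(C)C)(C(C)C)C(C)C | intermediate
19 | 5β,9β-dimethyl-5α-(3-oxopropyl)-10β-(ArCH2)-trans-decalin-6-one 1-(ethylene ketal) | O1CCOC12CC[C@@H]3[C@@](C)(CCC=O)C(=O)CC[C@@]3(C)[C@@H]2Cc2cc(Br)cc(Br)c2O[Si](C(C)C)(C(C)C)C(C)C | intermediate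
20 | 5β,9β-dimethyl-5α-(4-methylpent-3-en-1-yl)-10β-(ArCH2)-trans-decalin-6-one 1-(ethylene ketal) | O1CCOC12CC[C@@H]3[C@@](C)(CCC=C(C)C)C(=O)CC[C@@]3(C)[C@@H]2Cc2cc(Br)cc(Br)c2O[Si](C(C)C)(C(C)C)C(C)C | intermediate
21 | C6 hydrazone of 20 (NH2 anti to C5) | O1CCOC12CC[C@@H]3[C@@](C)(CCC=C(C)C)/C(=N/N)CC[C@@]3(C)[C@@H]2Cc2cc(Br)cc(Br)c2O[Si](C(C)C)(C(C)C)C(C)C | intermediate
22 | 6-bromo-5β,9β-dimethyl-5α-(4-methylpent-3-en-1-yl)-10β-(ArCH2)-trans-Δ6-octalin 1-(ethylene ketal) | O1CCOC12CC[C@@H]3[C@@](C)(CCC=C(C)C)C(Br)=CC[C@@]3(C)[C@@H]2Cc2cc(Br)cc(Br)c2O[Si](C(C)C)(C(C)C)C(C)C | intermediate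
23 | 6-bromo-5α-{2-[(2S)-3,3-dimethyloxiran-2-yl]ethyl}-5β,9β-dimethyl-10β-(ArCH2)-trans-Δ6-octalin 1-(ethylene ketal) | O1CCOC12CC[C@@H]3[C@@](C)(CC[C@@H]4OC4(C)C)C(Br)=CC[C@@]3(C)[C@@H]2Cc2cc(Br)cc(Br)c2O[Si](C(C)C)(C(C)C)C(C)C | intermediate
24 | 6β-bromo-5α-{2-[(2S)-3,3-dimethyloxiran-2-yl]ethyl}-5β,9β-dimethyl-10β-(ArCH2)-trans-decalin 1-(ethylene ketal) | O1CCOC12CC[C@@H]3[C@@](C)(CC[C@@H]4OC4(C)C)[C@H](Br)CC[C@@]3(C)[C@@H]2Cc2cc(Br)cc(Br)c2O[Si](C(C)C)(C(C)C)C(C)C | intermediate
25 | 6β-bromo-5α-[(3S)-4-bromo-3-hydroxy-4-methylpentyl]-5β,9β-dimethyl-10β-(ArCH2)-trans-decalin-1-one | O=C1CC[C@@H]2[C@@](C)(CC[C@H](O)C(C)(C)Br)[C@H](Br)CC[C@@]2(C)[C@@H]1Cc1cc(Br)cc(Br)c1O[Si](C(C)C)(C(C)C)C(C)C | intermediate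
26 | 6β-bromo-5α-[(3R)-3-bromo-4-chloro-4-methylpentyl]-5β,9β-dimethyl-10β-(ArCH2)-trans-decalin-1-one | O=C1CC[C@@H]2[C@@](C)(CC[C@@H](Br)C(C)(C)Cl)[C@H](Br)CC[C@@]2(C)[C@@H]1Cc1cc(Br)cc(Br)c1O[Si](C(C)C)(C(C)C)C(C)C | intermediate
27 | triisopropylsilyl ether of the target | C=C1CC[C@@H]2[C@@](C)(CC[C@@H](Br)C(C)(C)Cl)[C@H](Br)CC[C@@]2(C)[C@@H]1Cc1cc(Br)cc(Br)c1O[Si](C(C)C)(C(C)C)C(C)C | intermediate
28 | 2,4-dibromo-6-{[(1R,4aS,5R,6R,8aS)-6-bromo-5-[(3R)-3-bromo-4-chloro-4-methylpentyl]-5,8a-dimethyl-2-methylidenedecahydronaphthalen-1-yl]methyl}phenol | C=C1CC[C@@H]2[C@@](C)(CC[C@@H](Br)C(C)(C)Cl)[C@H](Br)CC[C@@]2(C)[C@@H]1Cc1cc(Br)cc(Br)c1O | target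

**Step count and risks**

Total step count: 24. Longest linear sequence: 23 steps (from 1 through steps 1, 2 and 4 to 24).

Steps most likely to fail:

1. Step 20 (HAT hydrogenation of the bromoalkene). Hydrogen-atom transfer to the hindered, electron-poor bromoalkene may be slow, so that loss of bromine from the radical or reductive opening of the epoxide competes. The fallback sets out from hydrazone 21 and comes back at 24. Oxidation of 21 with CuBr2 and t-BuOLi in THF should give the geminal dibromide F1. Epoxidation of its side chain under the conditions of step 19 should give the geminal dibromide epoxide F2. Removal of one bromine atom by radical reduction with (Me3Si)3SiH (one equivalent) and AIBN in PhMe at 80 °C should then give 24: the α-bromo radical at C6 takes its hydrogen on the α face for the same steric reason as in step 20. The epoxide is installed first so that this radical cannot cyclise onto the side-chain alkene.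

2. Step 22 (bromonium-mediated chlorination). The bromonium ion or tertiary cation may lose a proton to give an allylic bromide, chloride may open the ion at the secondary carbon, or bromonium transfer may erode the configuration. The fallback sets out from 24 and comes back at 26. Concentrated aqueous HCl in THF should open the epoxide with chloride at the tertiary carbon and hydrolyse the ketal, giving the chlorohydrin ketone F3. The secondary hydroxyl is then replaced with inversion under Appel conditions (PPh3, CBr4, CH2Cl2) to give 26. Each halogen is thus placed by a separate classical substitution instead of a bromine shift.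

3. Step 18 (bromination of the hydrazone). Over-bromination to the geminal dibromide and electrophilic attack of the brominating agent on the side-chain alkene may lower the return. The fallback sets out from ketone 20 and comes back at 22. Enolisation with KN(SiMe3)2 and trapping with PhNTf2 in THF at −78 °C should give the enol triflate F4 (C7 is the only enolisable position). Triflate-to-bromide exchange with LiBr, catalysed by [(C5Me5)Ru(NCMe)3]OTf in 1,3-dimethylimidazolidin-2-one at 80 °C, should then give 22. No electrophilic bromine source is used, and the catalyst does not insert into aryl bromides.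

Further compounds
F1 | step 20 | 6,6-dibromo-5β,9β-dimethyl-5α-(4-methylpent-3-en-1-yl)-10β-(ArCH2)-trans-decalin 1-(ethylene ketal) | O1CCOC12CC[C@@H]3[C@@](C)(CCC=C(C)C)C(Br)(Br)CC[C@@]3(C)[C@@H]2Cc2cc(Br)cc(Br)c2O[Si](C(C)C)(C(C)C)C(C)C
F2 | step 20 | 6,6-dibromo-5α-{2-[(2S)-3,3-dimethyloxiran-2-yl]ethyl}-5β,9β-dimethyl-10β-(ArCH2)-trans-decalin 1-(ethylene ketal) | O1CCOC12CC[C@@H]3[C@@](C)(CC[C@@H]4OC4(C)C)C(Br)(Br)CC[C@@]3(C)[C@@H]2Cc2cc(Br)cc(Br)c2O[Si](C(C)C)(C(C)C)C(C)C
F3 | step 22 | 6β-bromo-5α-[(3S)-4-chloro-3-hydroxy-4-methylpentyl]-5β,9β-dimethyl-10β-(ArCH2)-trans-decalin-1-one | O=C1CC[C@@H]2[C@@](C)(CC[C@H](O)C(C)(C)Cl)[C@H](Br)CC[C@@]2(C)[C@@H]1Cc1cc(Br)cc(Br)c1O[Si](C(C)C)(C(C)C)C(C)C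
F4 | step 18 | 5β,9β-dimethyl-5α-(4-methylpent-3-en-1-yl)-10β-(ArCH2)-trans-Δ6-octalin-6-yl trifluoromethanesulfonate 1-(ethylene ketal) | O1CCOC12CC[C@@H]3[C@@](C)(CCC=C(C)C)C(OS(=O)(=O)C(F)(F)F)=CC[C@@]3(C)[C@@H]2Cc2cc(Br)cc(Br)c2O[Si](C(C)C)(C(C)C)C(C)C
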